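**Retrosynthetic overview**

1. Numbering: side chain C1 (benzylic CH2) to C15 (CMe2); the oxolane is O–C12–C13–C14–C15. The arene is bought, and the oxolane is the only ring made.
2. End game: C5 acetate, desilylation at C14–O, then release of the hydroquinone from its dimethyl ether (oxidative demethylation to the quinone, dithionite reduction).
3. Key disconnection C1–C2: one-pot Zr-catalysed methylalumination of a terminal alkyne and Ni-catalysed coupling of the alkenylalane with a 2,5-dimethoxy-3-methylbenzyl chloride. This makes the C3 methyl branch, the (2E)-alkene and the fragment union together. The enabling feature is the array arene–C1H2–C2H=C3(CH3)–C4H2–C5H(O): a methyl-branched (E)-alkene between a benzylic carbon and a homoallylic carbinol, which is the imprint of a homopropargylic alcohol C5(OH)–C4H2–C3≡C2H.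
4. C4–C5: catalytic asymmetric propargylation of the C5 enal. C5–C12 with both remaining (E)-alkenes comes from geranyl acetate after SeO2 oxidation at C12.
5. Oxolane: C12 by asymmetric allylation, C14 by reagent-controlled epoxidation of the C14=C15 alkene, ring closure by 5-endo opening of the epoxide at C15 by the C12 hydroxyl.

Key step: step 14

Remark on the chemistry: the facial sense assigned to (S)-TRIP (Si-face addition to both enals) and to the L-fructose-derived Shi ketone ((S)-epoxide at C14) follows the accepted transition-state models; the antipodal catalyst would be used if MTPA ester analysis of 9 or 16 showed the opposite sense.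

**Route**

Step 1
Reactants: 1 4-methoxy-2-methylphenol
Product: 2 2-hydroxy-5-methoxy-3-methylbenzaldehyde
Conditions: MgCl2, Et3N, (CH2O)n, MeCN, reflux
Reagents that add atoms: paraformaldehyde (as formaldehyde), C=O
Why: Magnesium phenoxide-directed ortho-formylation (Casnati–Skattebøl reaction) should place the aldehyde at the only free ortho position, the hydroxymethyl intermediate being oxidised in situ by a second equivalent of formaldehyde.

Step 2
Reactants: 2 2-hydroxy-5-methoxy-3-methylbenzaldehyde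
Product: 3 2,5-dimethoxy-3-methylbenzaldehyde
Conditions: MeI, K2CO3, DMF, rt
Reagents that add atoms: iodomethane, CI
Why: Williamson O-methylation of the phenol under carbonate conditions is routine and should leave the aldehyde untouched.

Step 3
Reactants: 3 2,5-dimethoxy-3-methylbenzaldehyde
Product: 4 (2,5-dimethoxy-3-methylphenyl)methanol
Conditions: NaBH4, MeOH, 0 °C
Reagents that add atoms: none
Why: Borohydride reduction of an aromatic aldehyde to the benzylic alcohol should be clean and chemoselective.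

Step 4
Reactants: 4 (2,5-dimethoxy-3-methylphenyl)methanol
Product: 5 1-(chloromethyl)-2,5-dimethoxy-3-methylbenzene
Conditions: SOCl2, CH2Cl2, 0 °C
Reagents that add atoms: thionyl chloride, O=S(Cl)Cl
Why: Deoxychlorination of an electron-rich benzylic alcohol through its chlorosulfite should give the benzylic chloride, which is used promptly.

Step 5
Reactants: 6 geranyl acetate
Product: 7 (2E,6E)-8-hydroxy-3,7-dimethylocta-2,6-dien-1-yl acetate
Conditions: SeO2 (cat.), t-BuOOH, salicylic acid (cat.), CH2Cl2, rt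
Reagents that add atoms: tert-butyl hydroperoxide, CC(C)(C)OO (terminal oxidant; the oxygen atom is passed on through catalytic selenium dioxide, O=[Se]=O)
Why: Selenium dioxide allylic oxidation (ene reaction then [2,3]-sigmatropic shift) should oxidise the (E)-methyl group of the electron-rich terminal alkene, the acetate-bearing alkene being deactivated and the (6E) geometry following from the [2,3] shift.

Step 6
Reactants: 7 (2E,6E)-8-hydroxy-3,7-dimethylocta-2,6-dien-1-yl acetate
Product: 8 (2E,6E)-3,7-dimethyl-8-oxoocta-2,6-dien-1-yl acetate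
Conditions: MnO2, CH2Cl2, rt
Reagents that add atoms: none
Why: Manganese dioxide oxidation of a primary allylic alcohol should give the (E)-enal without touching the acetate or the alkene geometry.

Step 7
Reactants: 8 (2E,6E)-3,7-dimethyl-8-oxoocta-2,6-dien-1-yl acetate
Product: 9 (2E,6E,8S)-8-hydroxy-3,7-dimethylundeca-2,6,10-trien-1-yl acetate
Conditions: allylB(pin), (S)-TRIP (5 mol %), 4 Å molecular sieves, toluene, −30 °C
Reagents that add atoms: allylboronic acid pinacol ester, C=CCB1OC(C)(C)C(C)(C)O1
Why: Chiral phosphoric acid-catalysed allylboration through a chair six-membered transition state should add allyl to the Si face of the enal under control of (S)-TRIP, setting the C12 carbinol as S.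

Step 8
Reactants: 9 (2E,6E,8S)-8-hydroxy-3,7-dimethylundeca-2,6,10-trien-1-yl acetate
Product: 10 (2E,6E,8S)-8-hydroxy-3,7,11-trimethyldodeca-2,6,10-trien-1-yl acetate
Conditions: 2-methyl-2-butene (excess), second-generation Grubbs catalyst RuCl2(=CHPh)(PCy3)(H2IMes) (5 mol %), CH2Cl2, 40 °C
Reagents that add atoms: 2-methyl-2-butene, CC=C(C)C
Why: Olefin cross-metathesis with 2-methyl-2-butene should convert only the terminal vinyl group into the isopropylidene terminus, the trisubstituted alkenes being inert and propene being lost.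

Step 9
Reactants: 10 (2E,6E,8S)-8-hydroxy-3,7,11-trimethyldodeca-2,6,10-trien-1-yl acetate
Product: 12 (2E,6E)-7-[(2S,4S)-4-hydroxy-5,5-dimethyloxolan-2-yl]-3-methylocta-2,6-dien-1-yl acetate, via epoxy alcohol 11 (not isolated)
Conditions: L-fructose-derived Shi ketone (30 mol %), KHSO5 (Oxone), K2CO3, n-Bu4NHSO4, MeCN/dimethoxymethane/aq. Na2B4O7 buffer, 0 °C; then CSA (cat.), CH2Cl2, 0 °C
Reagents that add atoms: potassium peroxymonosulfate (Oxone), [K+].[O-]S(=O)(=O)OO
Why: Shi epoxidation (dioxirane, spiro transition state) with the enantiomeric ketone should epoxidise the only alkene lacking an allylic oxygen to the (14S)-epoxide, and acid should then trigger 5-endo-tet opening at the tertiary C15 by the C12 hydroxyl with C14 untouched, giving the 2,4-cis oxolane.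

Step 10
Reactants: 12 (2E,6E)-7-[(2S,4S)-4-hydroxy-5,5-dimethyloxolan-2-yl]-3-methylocta-2,6-dien-1-yl acetate
Product: 13 (2E,6E)-7-[(2S,4S)-4-(tert-butyldimethylsilyloxy)-5,5-dimethyloxolan-2-yl]-3-methylocta-2,6-dien-1-yl acetate
Conditions: TBSOTf, 2,6-lutidine, CH2Cl2, −78 to 0 °C
Reagents that add atoms: tert-butyldimethylsilyl trifluoromethanesulfonate, CC(C)(C)[Si](C)(C)OS(=O)(=O)C(F)(F)F
Why: Silylation with the silyl triflate and a hindered base should protect the hindered secondary alcohol next to the quaternary carbon.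

Step 11
Reactants: 13 (2E,6E)-7-[(2S,4S)-4-(tert-butyldimethylsilyloxy)-5,5-dimethyloxolan-2-yl]-3-methylocta-2,6-dien-1-yl acetate
Product: 14 (2E,6E)-7-[(2S,4S)-4-(tert-butyldimethylsilyloxy)-5,5-dimethyloxolan-2-yl]-3-methylocta-2,6-dien-1-ol
Conditions: K2CO3 (cat.), MeOH, rt
Reagents that add atoms: none
Why: Carbonate-catalysed transesterification with methanol should remove the primary allylic acetate while the silyl ether stays in place.

Step 12
Reactants: 14 (2E,6E)-7-[(2S,4S)-4-(tert-butyldimethylsilyloxy)-5,5-dimethyloxolan-2-yl]-3-methylocta-2,6-dien-1-ol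
Product: 15 (2E,6E)-7-[(2S,4S)-4-(tert-butyldimethylsilyloxy)-5,5-dimethyloxolan-2-yl]-3-methylocta-2,6-dienal
Conditions: MnO2, CH2Cl2, rt
Reagents that add atoms: none
Why: Manganese dioxide oxidation of the primary allylic alcohol should give the (2E)-enal under neutral conditions that do not isomerise the alkene.

Step 13
Reactants: 15 (2E,6E)-7-[(2S,4S)-4-(tert-butyldimethylsilyloxy)-5,5-dimethyloxolan-2-yl]-3-methylocta-2,6-dienal
Product: 16 (4S,5E,9E)-10-[(2S,4S)-4-(tert-butyldimethylsilyloxy)-5,5-dimethyloxolan-2-yl]-6-methylundeca-5,9-dien-1-yn-4-ol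
Conditions: allenylB(pin), (S)-TRIP (10 mol %), 4 Å molecular sieves, toluene, 0 °C
Reagents that add atoms: allenylboronic acid pinacol ester, C=C=CB1OC(C)(C)C(C)(C)O1
Why: Chiral phosphoric acid-catalysed propargylation (SE2' transfer from the allenylboronate through a six-membered transition state) should add to the Si face of the enal under catalyst control, setting the C5 carbinol as S independently of the remote ring stereocentres.

Step 14
Reactants: 16 (4S,5E,9E)-10-[(2S,4S)-4-(tert-butyldimethylsilyloxy)-5,5-dimethyloxolan-2-yl]-6-methylundeca-5,9-dien-1-yn-4-ol; 5 1-(chloromethyl)-2,5-dimethoxy-3-methylbenzene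
Product: 18 (2E,5S,6E,10E)-1-(2,5-dimethoxy-3-methylphenyl)-11-[(2S,4S)-4-(tert-butyldimethylsilyloxy)-5,5-dimethyloxolan-2-yl]-3,7-dimethyldodeca-2,6,10-trien-5-ol, via alkenylalane alkoxide 17 (not isolated)
Conditions: Me3Al (3.5 equiv), Cp2ZrCl2 (0.3 equiv), CH2Cl2, 0 °C to rt; volatiles removed; then 5, NiCl2(PPh3)2/n-BuLi (5 mol % zerovalent nickel), THF, rt
Reagents that add atoms: trimethylaluminium, C[Al](C)C
Why: Me3Al first deprotonates the C5 hydroxyl (methane lost), and Zr-catalysed syn-methylalumination of the terminal alkyne then places methyl on the internal carbon C3 and aluminium on the terminal carbon C2, fixing the (2E) geometry in alkenylalane 17; oxidative addition of the benzylic C–Cl bond of 5 to zerovalent nickel, alkenyl transfer from aluminium and reductive elimination then form the C1–C2 bond with retention of that geometry. The closest known reaction type is the Negishi carboalumination followed by nickel- or palladium-catalysed coupling of alkenylalanes with benzylic chlorides, as practised for polyprenylated quinones. No ring is closed and no stereocentre is created; C5, C12 and C14 are spectators, and the only new stereo-element, the C2=C3 alkene, is controlled by the syn-addition. The step needs regioselectivity (methyl to C3) and chemoselectivity for the alkyne over the two trisubstituted alkenes, both secured because the terminal alkyne is the only unsaturation that Me3Al/Cp2ZrCl2 carbometalates, and it needs alkenyl rather than methyl transfer to nickel, which is the normal preference of alkenyldimethylalanes. Keeping the alkenylalane at or below room temperature should avoid alkoxide-assisted E to Z isomerisation, and the switch to THF tempers the Lewis acidity of aluminium towards the electron-rich benzylic chloride and the silyl ether.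

Step 15
Reactants: 18 (2E,5S,6E,10E)-1-(2,5-dimethoxy-3-methylphenyl)-11-[(2S,4S)-4-(tert-butyldimethylsilyloxy)-5,5-dimethyloxolan-2-yl]-3,7-dimethyldodeca-2,6,10-trien-5-ol
Product: 19 (2E,5S,6E,10E)-1-(2,5-dimethoxy-3-methylphenyl)-11-[(2S,4S)-4-(tert-butyldimethylsilyloxy)-5,5-dimethyloxolan-2-yl]-3,7-dimethyldodeca-2,6,10-trien-5-yl acetate
Conditions: Ac2O, Et3N, DMAP (cat.), CH2Cl2, 0 °C
Reagents that add atoms: acetic anhydride, CC(=O)OC(C)=O
Why: DMAP-catalysed acylation of the only free hydroxyl should give the allylic acetate with retention at C5.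

Step 16
Reactants: 19 (2E,5S,6E,10E)-1-(2,5-dimethoxy-3-methylphenyl)-11-[(2S,4S)-4-(tert-butyldimethylsilyloxy)-5,5-dimethyloxolan-2-yl]-3,7-dimethyldodeca-2,6,10-trien-5-yl acetate
Product: 20 (2E,5S,6E,10E)-1-(2,5-dimethoxy-3-methylphenyl)-11-[(2S,4S)-4-hydroxy-5,5-dimethyloxolan-2-yl]-3,7-dimethyldodeca-2,6,10-trien-5-yl acetate
Conditions: HF·pyridine, pyridine, THF, 0 °C to rt
Reagents that add atoms: none
Why: Buffered fluoride desilylation should free the C14 hydroxyl without hydrolysing or ionising the allylic acetate.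

Step 17
Reactants: 20 (2E,5S,6E,10E)-1-(2,5-dimethoxy-3-methylphenyl)-11-[(2S,4S)-4-hydroxy-5,5-dimethyloxolan-2-yl]-3,7-dimethyldodeca-2,6,10-trien-5-yl acetate
Product: 22 (2E,5S,6E,10E)-1-(2,5-dihydroxy-3-methylphenyl)-11-[(2S,4S)-4-hydroxy-5,5-dimethyloxolan-2-yl]-3,7-dimethyldodeca-2,6,10-trien-5-yl acetate, via quinone 21 (not isolated)
Conditions: (NH4)2Ce(NO3)6, MeCN/H2O, 0 °C; then aq. Na2S2O4, EtOAc, rt, under argon
Reagents that add atoms: water, O
Why: Oxidative demethylation of the 1,4-dimethoxyarene by tetravalent cerium (two one-electron oxidations, water adding at the two ipso carbons, methanol lost) should give the para-quinone, which dithionite reduces to the hydroquinone under neutral conditions.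

**Compound list**

1 | 4-methoxy-2-methylphenol | COc1ccc(O)c(C)c1 | starting material
2 | 2-hydroxy-5-methoxy-3-methylbenzaldehyde | COc1cc(C)c(O)c(C=O)c1 | intermediate
3 | 2,5-dimethoxy-3-methylbenzaldehyde | COc1cc(C)c(OC)c(C=O)c1 | intermediate
4 | (2,5-dimethoxy-3-methylphenyl)methanol | COc1cc(C)c(OC)c(CO)c1 | intermediate
5 | 1-(chloromethyl)-2,5-dimethoxy-3-methylbenzene | COc1cc(C)c(OC)c(CCl)c1 | intermediate
6 | geranyl acetate, (2E)-3,7-dimethylocta-2,6-dien-1-yl acetate | CC(=O)OC/C=C(\C)CCC=C(C)C | starting material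
7 | (2E,6E)-8-hydroxy-3,7-dimethylocta-2,6-dien-1-yl acetate | CC(=O)OC/C=C(\C)CC/C=C(\C)CO | intermediate
8 | (2E,6E)-3,7-dimethyl-8-oxoocta-2,6-dien-1-yl acetate | CC(=O)OC/C=C(\C)CC/C=C(\C)C=O | intermediate
9 | (2E,6E,8S)-8-hydroxy-3,7-dimethylundeca-2,6,10-trien-1-yl acetate | CC(=O)OC/C=C(\C)CC/C=C(\C)[C@@H](O)CC=C | intermediate
10 | (2E,6E,8S)-8-hydroxy-3,7,11-trimethyldodeca-2,6,10-trien-1-yl acetate | CC(=O)OC/C=C(\C)CC/C=C(\C)[C@@H](O)CC=C(C)C | intermediate
11 | (2E,6E,8S)-9-[(2S)-3,3-dimethyloxiran-2-yl]-8-hydroxy-3,7-dimethylnona-2,6-dien-1-yl acetate (epoxy alcohol, not isolated) | CC(=O)OC/C=C(\C)CC/C=C(\C)[C@@H](O)C[C@@H]1OC1(C)C | intermediate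
12 | (2E,6E)-7-[(2S,4S)-4-hydroxy-5,5-dimethyloxolan-2-yl]-3-methylocta-2,6-dien-1-yl acetate | CC(=O)OC/C=C(\C)CC/C=C(\C)[C@@H]1C[C@H](O)C(C)(C)O1 | intermediate
13 | (2E,6E)-7-[(2S,4S)-4-(tert-butyldimethylsilyloxy)-5,5-dimethyloxolan-2-yl]-3-methylocta-2,6-dien-1-yl acetate | CC(=O)OC/C=C(\C)CC/C=C(\C)[C@@H]1C[C@H](O[Si](C)(C)C(C)(C)C)C(C)(C)O1 | intermediate
14 | (2E,6E)-7-[(2S,4S)-4-(tert-butyldimethylsilyloxy)-5,5-dimethyloxolan-2-yl]-3-methylocta-2,6-dien-1-ol | OC/C=C(\C)CC/C=C(\C)[C@@H]1C[C@H](O[Si](C)(C)C(C)(C)C)C(C)(C)O1 | intermediate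
15 | (2E,6E)-7-[(2S,4S)-4-(tert-butyldimethylsilyloxy)-5,5-dimethyloxolan-2-yl]-3-methylocta-2,6-dienal | O=C/C=C(\C)CC/C=C(\C)[C@@H]1C[C@H](O[Si](C)(C)C(C)(C)C)C(C)(C)O1 | intermediate
16 | (4S,5E,9E)-10-[(2S,4S)-4-(tert-butyldimethylsilyloxy)-5,5-dimethyloxolan-2-yl]-6-methylundeca-5,9-dien-1-yn-4-ol | C#CC[C@H](O)/C=C(\C)CC/C=C(\C)[C@@H]1C[C@H](O[Si](C)(C)C(C)(C)C)C(C)(C)O1 | intermediate
17 | (E)-alkenyl(dimethyl)alane of 16 carrying the C5 dimethylaluminium alkoxide (not isolated) | C[Al](C)O[C@H](/C=C(\C)CC/C=C(\C)[C@@H]1C[C@H](O[Si](C)(C)C(C)(C)C)C(C)(C)O1)C/C(C)=C/[Al](C)C | intermediate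
18 | (2E,5S,6E,10E)-1-(2,5-dimethoxy-3-methylphenyl)-11-[(2S,4S)-4-(tert-butyldimethylsilyloxy)-5,5-dimethyloxolan-2-yl]-3,7-dimethyldodeca-2,6,10-trien-5-ol | O[C@H](/C=C(\C)CC/C=C(\C)[C@@H]1C[C@H](O[Si](C)(C)C(C)(C)C)C(C)(C)O1)C/C(C)=C/Cc1cc(OC)cc(C)c1OC | intermediate
19 | (2E,5S,6E,10E)-1-(2,5-dimethoxy-3-methylphenyl)-11-[(2S,4S)-4-(tert-butyldimethylsilyloxy)-5,5-dimethyloxolan-2-yl]-3,7-dimethyldodeca-2,6,10-trien-5-yl acetate | CC(=O)O[C@H](/C=C(\C)CC/C=C(\C)[C@@H]1C[C@H](O[Si](C)(C)C(C)(C)C)C(C)(C)O1)C/C(C)=C/Cc1cc(OC)cc(C)c1OC | intermediate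
20 | (2E,5S,6E,10E)-1-(2,5-dimethoxy-3-methylphenyl)-11-[(2S,4S)-4-hydroxy-5,5-dimethyloxolan-2-yl]-3,7-dimethyldodeca-2,6,10-trien-5-yl acetate | CC(=O)O[C@H](/C=C(\C)CC/C=C(\C)[C@@H]1C[C@H](O)C(C)(C)O1)C/C(C)=C/Cc1cc(OC)cc(C)c1OC | intermediate
21 | (2E,5S,6E,10E)-11-[(2S,4S)-4-hydroxy-5,5-dimethyloxolan-2-yl]-3,7-dimethyl-1-(5-methyl-3,6-dioxocyclohexa-1,4-dien-1-yl)dodeca-2,6,10-trien-5-yl acetate (quinone, not isolated) | CC(=O)O[C@H](/C=C(\C)CC/C=C(\C)[C@@H]1C[C@H](O)C(C)(C)O1)C/C(C)=C/CC1=CC(=O)C=C(C)C1=O | intermediate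
22 | (2E,5S,6E,10E)-1-(2,5-dihydroxy-3-methylphenyl)-11-[(2S,4S)-4-hydroxy-5,5-dimethyloxolan-2-yl]-3,7-dimethyldodeca-2,6,10-trien-5-yl acetate | CC(=O)O[C@H](/C=C(\C)CC/C=C(\C)[C@@H]1C[C@H](O)C(C)(C)O1)C/C(C)=C/Cc1cc(O)cc(C)c1O | target

**Step count and risks**

Total step count: 17. Longest linear sequence: 13 steps (6 to 22, steps 5 to 17); the arene branch (1 to 5) joins at step 14.

Steps most likely to fail:

Step 14. The dimethylaluminium alkoxide formed from the free C5 hydroxyl may slow the methylalumination or hold the alkenyl–aluminium bond in a chelate that transmetalates slowly to nickel, so that reductive homocoupling of the benzylic chloride or methyl transfer could compete. Alkoxide-assisted E to Z isomerisation on warming would erode the alkene geometry. The fallback sets out from 16 and 5 and comes back at 18. The same methylalumination of 16 would be quenched with I2 in THF at −30 °C to give (1E,4S,5E,9E)-1-iodo-2,6-dimethyl-10-[(2S,4S)-4-(tert-butyldimethylsilyloxy)-5,5-dimethyloxolan-2-yl]undeca-1,5,9-trien-4-ol F1. Chloride 5 would be converted with zinc dust and LiCl in THF into (2,5-dimethoxy-3-methylbenzyl)zinc chloride F2. A Negishi coupling of the two (Pd(PPh3)4, zerovalent palladium, THF, rt, excess of the zinc reagent to allow for the free hydroxyl) should then give 18. Carbometalation and cross-coupling are thus separated, and the nucleophilic role passes from the aluminium on the alkene to zinc on the benzylic partner.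

Step 9. The free homoallylic hydroxyl may disturb the spiro transition state of the dioxirane and lower the facial selectivity at C14=C15. Ionisation of the allylic C12–O bond could also compete with the 5-endo closure. The fallback sets out from 10 and comes back at 12. Buffered mCPBA (NaHCO3, CH2Cl2, 0 °C) would epoxidise the same, most electron-rich alkene without facial control, giving 11 together with (2E,6E,8S)-9-[(2R)-3,3-dimethyloxiran-2-yl]-8-hydroxy-3,7-dimethylnona-2,6-dien-1-yl acetate F3. CSA would close both to 12 and the 2,4-trans oxolane (2E,6E)-7-[(2S,4R)-4-hydroxy-5,5-dimethyloxolan-2-yl]-3-methylocta-2,6-dien-1-yl acetate F4. Dess–Martin oxidation of the mixture would converge both on the single ketone (2E,6E)-7-[(2S)-5,5-dimethyl-4-oxooxolan-2-yl]-3-methylocta-2,6-dien-1-yl acetate F5. CBS reduction ((R)-2-methyl-CBS-oxazaborolidine, catecholborane, toluene, −78 °C) should return 12, the reagent preference being reinforced by hydride approach anti to the C12 alkenyl group. C14 is then set at the ketone stage, by reagent control and relay from C12, instead of at the alkene.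

Step 13. Addition to the β,β-disubstituted, less electrophilic enal may be slow enough for an uncatalysed background pathway to erode enantiofacial control, which would leave a C5 epimer that is hard to remove later. The fallback sets out from 15 and comes back at 16. A zinc-mediated Barbier propargylation (propargyl bromide, Zn, THF/aq. NH4Cl) would give 16 together with its carbinol epimer (4R,5E,9E)-10-[(2S,4S)-4-(tert-butyldimethylsilyloxy)-5,5-dimethyloxolan-2-yl]-6-methylundeca-5,9-dien-1-yn-4-ol F6. Lipase-catalysed acylation (Amano lipase PS, vinyl acetate, t-BuOMe, rt) should, by the empirical rule for secondary alcohols with the alkenyl chain as the large group, acetylate the (4R)-epimer to (4R,5E,9E)-10-[(2S,4S)-4-(tert-butyldimethylsilyloxy)-5,5-dimethyloxolan-2-yl]-6-methylundeca-5,9-dien-1-yn-4-yl acetate F7. Alcohol 16 would be left unreacted and separated by chromatography.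

**Further compounds**

F1 | step 14 | (1E,4S,5E,9E)-1-iodo-2,6-dimethyl-10-[(2S,4S)-4-(tert-butyldimethylsilyloxy)-5,5-dimethyloxolan-2-yl]undeca-1,5,9-trien-4-ol | O[C@H](/C=C(\C)CC/C=C(\C)[C@@H]1C[C@H](O[Si](C)(C)C(C)(C)C)C(C)(C)O1)C/C(C)=C/I
F2 | step 14 | (2,5-dimethoxy-3-methylbenzyl)zinc chloride | COc1cc(C)c(OC)c(C[Zn]Cl)c1
F3 | step 9 | (2E,6E,8S)-9-[(2R)-3,3-dimethyloxiran-2-yl]-8-hydroxy-3,7-dimethylnona-2,6-dien-1-yl acetate | CC(=O)OC/C=C(\C)CC/C=C(\C)[C@@H](O)C[C@H]1OC1(C)C
F4 | step 9 | (2E,6E)-7-[(2S,4R)-4-hydroxy-5,5-dimethyloxolan-2-yl]-3-methylocta-2,6-dien-1-yl acetate | CC(=O)OC/C=C(\C)CC/C=C(\C)[C@@H]1C[C@@H](O)C(C)(C)O1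
F5 | step 9 | (2E,6E)-7-[(2S)-5,5-dimethyl-4-oxooxolan-2-yl]-3-methylocta-2,6-dien-1-yl acetate | CC(=O)OC/C=C(\C)CC/C=C(\C)[C@@H]1CC(=O)C(C)(C)O1
F6 | step 13 | (4R,5E,9E)-10-[(2S,4S)-4-(tert-butyldimethylsilyloxy)-5,5-dimethyloxolan-2-yl]-6-methylundeca-5,9-dien-1-yn-4-ol | C#CC[C@@H](O)/C=C(\C)CC/C=C(\C)[C@@H]1C[C@H](O[Si](C)(C)C(C)(C)C)C(C)(C)O1
F7 | step 13 | (4R,5E,9E)-10-[(2S,4S)-4-(tert-butyldimethylsilyloxy)-5,5-dimethyloxolan-2-yl]-6-methylundeca-5,9-dien-1-yn-4-yl acetate | C#CC[C@@H](OC(C)=O)/C=C(\C)CC/C=C(\C)[C@@H]1C[C@H](O[Si](C)(C)C(C)(C)C)C(C)(C)O1
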